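**Plan**

1. The C2–H bond is disconnected first: (2S)-candidone goes back to the flat 5,7-dimethoxy-8-prenylflavone, so the only stereocentre is made last.
2. Ring C of the flavone is then cut at C4a–C4, C4–C3 and O1–C2 in one operation. This works because the pyranone is only a phenolic oxygen (O1 on C8a) beside C4a, a one-carbon carbonyl (C4) and a phenyl-bearing two-carbon unit (C3–C2), that is, an ortho-iodophenol, carbon monoxide and phenylacetylene.
3. The ring A iodophenol is traced to 3,5-dimethoxyphenol by two carbamate-directed ortho-metalations, the first bringing in the prenyl chain (future C8), the second the iodine (future C4a).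
4. Forward: ring A is completed, ring C closes in the carbonylative annulation that also attaches ring B (the phenyl of the alkyne), then C2=C3 is reduced.
5. Stereochemistry: the (2S) centre comes from ligand-controlled hydride delivery by a chiral bisphosphine–CuH catalyst to the Re face of C2 of the flavone.

Key step: step 5

Assumption: the facial sense of the SEGPHOS-ligated CuH on a 2-arylchromone is assigned by analogy; the ligand antipode that delivers hydride to the Re face of C2 is the one meant, written below as (S)-DTBM-SEGPHOS.

**Route**

Step 1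
Reactants: 1 3,5-dimethoxyphenol; 2 N,N-diethylcarbamoyl chloride
Product: 3 3,5-dimethoxyphenyl N,N-diethylcarbamate
Conditions: NaH, THF, 0 °C to rt
Reagents that add atoms: N,N-diethylcarbamoyl chloride, CCN(CC)C(Cl)=O
Why: O-carbamoylation of the sodium phenoxide (acyl substitution) is routine and installs the strongest oxygen-based director for ortho-metalation, which also protects the phenol.

Step 2
Reactants: 3 3,5-dimethoxyphenyl N,N-diethylcarbamate; 4 prenyl bromide (1-bromo-3-methylbut-2-ene)
Product: 7 3,5-dimethoxy-2-(3-methylbut-2-en-1-yl)phenyl N,N-diethylcarbamate, via aryllithium 5 (not isolated), via arylcopper 6 (not isolated)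
Conditions: s-BuLi, TMEDA, THF, −78 °C; CuBr·SMe2, −78 to −40 °C; prenyl bromide, −78 °C to rt
Reagents that add atoms: prenyl bromide, CC(C)=CCBr
Why: Directed ortho-metalation (Snieckus type) should occur at the C–H flanked by the carbamate and a methoxy group, and after transmetalation to copper, which also suppresses the anionic ortho-Fries shift, the arylcopper should displace bromide at the primary carbon of prenyl bromide (SN2 allylation) to give the linear prenyl arene.

Step 3
Reactants: 7 3,5-dimethoxy-2-(3-methylbut-2-en-1-yl)phenyl N,N-diethylcarbamate; 8 iodine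
Product: 10 2-iodo-3,5-dimethoxy-6-(3-methylbut-2-en-1-yl)phenyl N,N-diethylcarbamate, via aryllithium 9 (not isolated)
Conditions: s-BuLi, TMEDA, THF, −78 °C; I2 in THF, −78 °C; aq. Na2S2O3
Reagents that add atoms: iodine, II
Why: A second directed ortho-metalation under kinetic conditions should remove the remaining ring proton between carbamate and methoxy in preference to the proton between the two methoxy groups and to the benzylic CH2, and the aryllithium should be iodinated at −78 °C faster than iodine engages the trisubstituted alkene.

Step 4
Reactants: 10 2-iodo-3,5-dimethoxy-6-(3-methylbut-2-en-1-yl)phenyl N,N-diethylcarbamate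
Product: 11 2-iodo-3,5-dimethoxy-6-(3-methylbut-2-en-1-yl)phenol
Conditions: NaOH (excess), EtOH–H2O, reflux; then aq. NH4Cl
Reagents that add atoms: none
Why: Alkaline hydrolysis of the aryl carbamate (acyl substitution at the carbonyl, slow at a di-ortho-substituted ester and therefore run with excess base at reflux) should free the phenol while aryl iodide, methyl ethers and prenyl group are inert to hydroxide.

Step 5
Reactants: 11 2-iodo-3,5-dimethoxy-6-(3-methylbut-2-en-1-yl)phenol; 12 carbon monoxide; 13 phenylacetylene
Product: 16 5,7-dimethoxy-8-(3-methylbut-2-en-1-yl)flavone, via ynone 14 (not isolated), via enaminone 15 (not isolated)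
Conditions: PdCl2(dppf) (cat.), CO (20 bar), Et2NH (solvent), 120 °C, autoclave
Reagents that add atoms: carbon monoxide, [C-]#[O+]; phenylacetylene, C#Cc1ccccc1
Why: Zerovalent palladium, formed in situ from PdCl2(dppf), should insert into the C–I bond of 11, carbon monoxide then inserts to give an aroylpalladium species, and coupling with the amine-deprotonated alkyne followed by reductive elimination delivers ynone 14 (bonds C4a–C4 and C4–C3). Diethylamine adds to the ynone to give enaminone 15, and the ortho phenol oxygen attacks the amine-bearing carbon and expels the amine (bond O1–C2), which is the 6-endo mode of closure (addition–elimination at the β-carbon) and not the 5-exo attack at the α-carbon that would lead to the aurone. The closest known reaction type is the carbonylative Sonogashira annulation of ortho-iodophenols with terminal alkynes to flavones in a secondary amine. No stereocentre is formed, the flat flavone being the substrate of the later asymmetric step. The selectivities needed are carbonylative over direct alkyne coupling and alkyne capture over aminocarbonylation, which the high CO pressure, the electron-rich di-ortho-substituted arylpalladium (fast CO insertion, slow direct coupling) and the copper-free conditions should secure. The prenyl alkene should remain a spectator because it sits meta to the palladated carbon, out of reach of intramolecular carbopalladation, and is trisubstituted.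

Step 6
Reactants: 16 5,7-dimethoxy-8-(3-methylbut-2-en-1-yl)flavone
Product: 18 candidone, (2S)-5,7-dimethoxy-8-(3-methylbut-2-en-1-yl)-2-phenyl-2,3-dihydro-4H-chromen-4-one, via silyl enol ether 17 (not isolated)
Conditions: Cu(OAc)2 (cat.), (S)-DTBM-SEGPHOS (cat.), (EtO)2MeSiH, toluene, 0 °C to rt; then 1 M HCl, THF, 0 °C
Reagents that add atoms: none
Why: Asymmetric conjugate reduction by a bisphosphine-ligated CuH should deliver hydride to the Re face of C2 of the vinylogous ester under control of the chiral ligand, making C2 (S), while silylation of the copper enolate to 17 shields C4 from 1,2-reduction, the isolated prenyl alkene is not a substrate for CuH, and the mild acidic hydrolysis of 17 avoids the base-induced ring opening that would racemise C2.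

**Compound list**

1 | 3,5-dimethoxyphenol | COc1cc(O)cc(OC)c1 | starting material
2 | N,N-diethylcarbamoyl chloride | CCN(CC)C(Cl)=O | starting material
3 | 3,5-dimethoxyphenyl N,N-diethylcarbamate | CCN(CC)C(=O)Oc1cc(OC)cc(OC)c1 | intermediate
4 | prenyl bromide (1-bromo-3-methylbut-2-ene) | CC(C)=CCBr | starting material
5 | aryllithium, 2-(diethylcarbamoyloxy)-4,6-dimethoxyphenyllithium | [Li]c1c(OC)cc(OC)cc1OC(=O)N(CC)CC | intermediate
6 | arylcopper, 2-(diethylcarbamoyloxy)-4,6-dimethoxyphenylcopper | [Cu]c1c(OC)cc(OC)cc1OC(=O)N(CC)CC | intermediate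
7 | 3,5-dimethoxy-2-(3-methylbut-2-en-1-yl)phenyl N,N-diethylcarbamate | CCN(CC)C(=O)Oc1cc(OC)cc(OC)c1CC=C(C)C | intermediate
8 | iodine | II | starting material
9 | aryllithium, 2-(diethylcarbamoyloxy)-4,6-dimethoxy-3-(3-methylbut-2-en-1-yl)phenyllithium | [Li]c1c(OC)cc(OC)c(CC=C(C)C)c1OC(=O)N(CC)CC | intermediate
10 | 2-iodo-3,5-dimethoxy-6-(3-methylbut-2-en-1-yl)phenyl N,N-diethylcarbamate | CCN(CC)C(=O)Oc1c(I)c(OC)cc(OC)c1CC=C(C)C | intermediate
11 | 2-iodo-3,5-dimethoxy-6-(3-methylbut-2-en-1-yl)phenol | Oc1c(I)c(OC)cc(OC)c1CC=C(C)C | intermediate
12 | carbon monoxide | [C-]#[O+] | starting material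
13 | phenylacetylene | C#Cc1ccccc1 | starting material
14 | ynone, 1-[2-hydroxy-4,6-dimethoxy-3-(3-methylbut-2-en-1-yl)phenyl]-3-phenylprop-2-yn-1-one | COc1cc(OC)c(C(=O)C#Cc2ccccc2)c(O)c1CC=C(C)C | intermediate
15 | enaminone, (E)-3-(diethylamino)-1-[2-hydroxy-4,6-dimethoxy-3-(3-methylbut-2-en-1-yl)phenyl]-3-phenylprop-2-en-1-one | COc1cc(OC)c(C(=O)/C=C(/N(CC)CC)c2ccccc2)c(O)c1CC=C(C)C | intermediate
16 | 5,7-dimethoxy-8-(3-methylbut-2-en-1-yl)flavone | COc1cc(OC)c2c(c1CC=C(C)C)OC(c1ccccc1)=CC2=O | intermediate
17 | silyl enol ether, (2S)-4-[diethoxy(methyl)silyloxy]-5,7-dimethoxy-8-(3-methylbut-2-en-1-yl)-2-phenyl-2H-chromene | COc1cc(OC)c2c(c1CC=C(C)C)O[C@H](c1ccccc1)C=C2O[Si](C)(OCC)OCC | intermediate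
18 | candidone, (2S)-5,7-dimethoxy-8-(3-methylbut-2-en-1-yl)flavanone | COc1cc(OC)c2c(c1CC=C(C)C)O[C@H](c1ccccc1)CC2=O | target

**Count and risks**

Total steps: 6. Longest linear sequence: 6 steps (1 to 18).

Steps most likely to fail:

1. Step 6. Hydride transfer to the electron-rich, 2-aryl-substituted vinylogous ester may be sluggish or poorly face-selective, and further 1,2-reduction or ring opening during work-up would erode yield or enantiopurity. The fallback sets out from 16 and gives up catalyst-controlled conjugate reduction for resolution. Achiral 1,4-reduction with LiBH(s-Bu)3 in THF at −78 °C should give racemic 5,7-dimethoxy-8-prenylflavanone F1. Kinetic resolution by asymmetric transfer hydrogenation follows (RuCl(p-cymene)[(R,R)-TsDPEN] or its antipode, HCO2H/Et3N), with the catalyst antipode chosen to reduce the (2R)-ketone faster, to the cis-(2R,4R)-flavan-4-ol F2. The unreacted (2S)-ketone is separated by chromatography; the fallback returns to the route at 18.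

2. Step 5. Oxidative addition at the hindered, electron-rich C–I bond may be slow; direct alkyne coupling (leading on to a benzofuran), capture of the aroylpalladium by diethylamine, or 5-exo closure may compete with the carbonylative 6-endo path. The fallback sets out from 11 and builds the ynone without CO or palladium. Protection with MOMCl/i-Pr2NEt should give the methoxymethyl ether F3. Iodine–lithium exchange (n-BuLi, THF, −78 °C) and addition to 3-phenylprop-2-ynal give the racemic propargylic alcohol F4, and MnO2 in CH2Cl2 oxidises it to the MOM-protected ynone F5. HCl in MeOH removes the MOM group to return to the route at ynone 14, here isolated, which Et2NH in EtOH closes to 16.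

3. Step 3. Deprotonation may occur at the benzylic/allylic CH2 (lateral metalation with carbamoyl migration) or between the two methoxy groups instead of beside the carbamate, and iodine may be consumed by the alkene. The fallback sets out from 3 and places iodine before the alkene exists. s-BuLi/TMEDA then I2 should give 2-iodo-3,5-dimethoxyphenyl N,N-diethylcarbamate F6, and NaOH in EtOH–H2O at reflux gives 2-iodo-3,5-dimethoxyphenol F7. Allyl bromide/K2CO3 in acetone gives the allyl ether F8, and aromatic Claisen rearrangement (PhNEt2, 190 °C) to the only free ortho position gives 2-allyl-6-iodo-3,5-dimethoxyphenol F9. Cross-metathesis with 2-methylbut-2-ene (second-generation Grubbs catalyst, CH2Cl2, 40 °C) converts allyl into prenyl and returns to the route at 11.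

**Further compounds**

F1 | step 6 | racemic 5,7-dimethoxy-8-(3-methylbut-2-en-1-yl)flavanone | COc1cc(OC)c2c(c1CC=C(C)C)OC(c1ccccc1)CC2=O
F2 | step 6 | (2R,4R)-5,7-dimethoxy-8-(3-methylbut-2-en-1-yl)flavan-4-ol | COc1cc(OC)c2c(c1CC=C(C)C)O[C@@H](c1ccccc1)C[C@H]2O
F3 | step 5 | 2-iodo-1,5-dimethoxy-3-(methoxymethoxy)-4-(3-methylbut-2-en-1-yl)benzene | COCOc1c(I)c(OC)cc(OC)c1CC=C(C)C
F4 | step 5 | racemic 1-[2,4-dimethoxy-6-(methoxymethoxy)-5-(3-methylbut-2-en-1-yl)phenyl]-3-phenylprop-2-yn-1-ol | COCOc1c(C(O)C#Cc2ccccc2)c(OC)cc(OC)c1CC=C(C)C
F5 | step 5 | 1-[2,4-dimethoxy-6-(methoxymethoxy)-5-(3-methylbut-2-en-1-yl)phenyl]-3-phenylprop-2-yn-1-one | COCOc1c(C(=O)C#Cc2ccccc2)c(OC)cc(OC)c1CC=C(C)C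
F6 | step 3 | 2-iodo-3,5-dimethoxyphenyl N,N-diethylcarbamate | CCN(CC)C(=O)Oc1cc(OC)cc(OC)c1I
F7 | step 3 | 2-iodo-3,5-dimethoxyphenol | COc1cc(O)c(I)c(OC)c1
F8 | step 3 | 1-(allyloxy)-2-iodo-3,5-dimethoxybenzene | C=CCOc1cc(OC)cc(OC)c1I
F9 | step 3 | 2-allyl-6-iodo-3,5-dimethoxyphenol | C=CCc1c(O)c(I)c(OC)cc1OC
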